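**Retrosynthetic overview**

1. Target 18 ⇐ removal of three MOM groups ⇐ isoflavone 17 ⇐ loss of water across C2–C3 of 3-hydroxyisoflavanone 16.
2. 16 ⇐ C3–C4 bond of the pyranone ring C. C4 (carbonyl carbon on ring A) and C3 (the carbon carrying ring B) are both carbonyl carbons in the O1–C2-tethered open form 15, so the bond needs polarity inversion at C4 (carbene acyl anion).
3. 15 ⇐ O1–C2 ether bond from phenol 14 and α-bromoketone 9. Ring A is mirror-symmetric (oxygens at C5/C7, prenyls at C6/C8), so either ortho hydroxyl of the aldehyde may carry the tether.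
4. 14 ⇐ 2,4,6-trihydroxybenzaldehyde by double nuclear prenylation and bis-MOM protection. 9 ⇐ 2',4'-dihydroxyacetophenone by Claisen rearrangement of its 1,1-dimethylallyl ether (the ether that gives a normal prenyl group), MOM/methyl differentiation and bromination through the enol silane.
5. Rings A and B are bought; ring C is the only ring formed (step 10) and is made aromatic in step 11.

Key step: step 10

Assumption: the target has no stereogenic element, so "single enantiomer" is read as the single constitutional isomer drawn, and the one stereocentre met on the way (C3 of 16) is made racemic and then removed; in steps 8 and 12 the partly protected phenols that precede the named product form in no fixed order and are not numbered.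

**Route**

Step 1
Reactants: 1 2',4'-dihydroxyacetophenone; 2 3-chloro-3-methylbut-1-yne
Product: 3 1-[2-hydroxy-4-(2-methylbut-3-yn-2-yloxy)phenyl]ethan-1-one
Conditions: K2CO3, KI, CuI (cat.), acetone, 55 °C
Reagents that add atoms: none
Why: Copper-assisted Williamson-type O-propargylation with the tertiary propargylic chloride takes place only at the 4-OH, because the 2-OH is held in a hydrogen bond to the acetyl group.

Step 2
Reactants: 3 1-[2-hydroxy-4-(2-methylbut-3-yn-2-yloxy)phenyl]ethan-1-one
Product: 4 1-[2-hydroxy-4-(2-methylbut-3-en-2-yloxy)phenyl]ethan-1-one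
Conditions: H2 (1 atm), Lindlar catalyst, quinoline, EtOAc, rt
Reagents that add atoms: none
Why: Lindlar semihydrogenation stops the terminal alkyne at the alkene on the poisoned catalyst and gives the 1,1-dimethylallyl ether needed for the rearrangement.

Step 3
Reactants: 4 1-[2-hydroxy-4-(2-methylbut-3-en-2-yloxy)phenyl]ethan-1-one
Product: 5 1-[2,4-dihydroxy-3-(3-methylbut-2-en-1-yl)phenyl]ethan-1-one
Conditions: PhNEt2, 130 °C, Ar
Reagents that add atoms: none
Why: The aromatic Claisen rearrangement ([3,3]) of a 1,1-dimethylallyl ether delivers the allyl terminus to the ring and so gives a normal prenyl group; the hydrogen-bonded 2-OH/acetyl pair makes the C3–C4 ring bond the more olefinic one, which should direct migration to C3 between the two oxygens and not to C5.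

Step 4
Reactants: 5 1-[2,4-dihydroxy-3-(3-methylbut-2-en-1-yl)phenyl]ethan-1-one
Product: 6 1-[2-hydroxy-4-(methoxymethoxy)-3-(3-methylbut-2-en-1-yl)phenyl]ethan-1-one
Conditions: MOMCl (1.1 equiv), i-Pr2NEt, CH2Cl2, 0 °C to rt
Reagents that add atoms: chloromethyl methyl ether, COCCl
Why: Williamson-type O-alkylation with MOMCl occurs at the free 4-OH, while the chelated 2-OH does not react under amine base.

Step 5
Reactants: 6 1-[2-hydroxy-4-(methoxymethoxy)-3-(3-methylbut-2-en-1-yl)phenyl]ethan-1-one
Product: 7 1-[2-methoxy-4-(methoxymethoxy)-3-(3-methylbut-2-en-1-yl)phenyl]ethan-1-one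
Conditions: MeI, K2CO3, DMF, 40 °C
Reagents that add atoms: iodomethane, CI
Why: O-Methylation (Williamson) of the chelated phenol with carbonate in DMF is the usual way to cap a 2-hydroxyacetophenone and leaves the MOM ether and the prenyl group alone.

Step 6
Reactants: 7 1-[2-methoxy-4-(methoxymethoxy)-3-(3-methylbut-2-en-1-yl)phenyl]ethan-1-one
Product: 9 2-bromo-1-[2-methoxy-4-(methoxymethoxy)-3-(3-methylbut-2-en-1-yl)phenyl]ethan-1-one, via trimethylsilyl enol ether 8 (not isolated)
Conditions: LiHMDS, TMSCl, THF, −78 °C; then NBS, NaHCO3, THF, −78 to 0 °C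
Reagents that add atoms: N-bromosuccinimide, O=C1CCC(=O)N1Br; chlorotrimethylsilane, C[Si](C)(C)Cl (silicon only in 8)
Why: Kinetic enolisation and O-silylation of the methyl ketone give the enol silane, the most nucleophilic π-system present, so electrophilic bromination with NBS at low temperature should occur at the α-carbon and not at the prenyl alkene or the arene.

Step 7
Reactants: 10 2,4,6-trihydroxybenzaldehyde; 11 prenyl bromide (2.1 equiv)
Product: 13 2,4,6-trihydroxy-3,5-bis(3-methylbut-2-en-1-yl)benzaldehyde, via mono-prenyl aldehyde 12 (not isolated)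
Conditions: 10% aq. KOH, 0 °C to rt, N2
Reagents that add atoms: none
Why: Nuclear C-prenylation of the phloroglucinol polyphenoxide in water (the deoxyhumulone-type alkylation of acylphloroglucinols) is favoured over O-alkylation by hydrogen bonding to the phenoxide oxygens; the two free ring positions are equivalent, and mono-, O- and gem-alkylated by-products are removed by chromatography.

Step 8
Reactants: 13 2,4,6-trihydroxy-3,5-bis(3-methylbut-2-en-1-yl)benzaldehyde
Product: 14 2-hydroxy-4,6-bis(methoxymethoxy)-3,5-bis(3-methylbut-2-en-1-yl)benzaldehyde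
Conditions: MOMCl (2.3 equiv), i-Pr2NEt, CH2Cl2, 0 °C to rt
Reagents that add atoms: chloromethyl methyl ether, COCCl
Why: MOM ether formation stops after two groups, the standard outcome for 2,4,6-trihydroxyacylbenzenes, because the last ortho hydroxyl is locked in a hydrogen bond to the formyl group; the mirror symmetry of 13 allows only one bis-ether.

Step 9
Reactants: 14 2-hydroxy-4,6-bis(methoxymethoxy)-3,5-bis(3-methylbut-2-en-1-yl)benzaldehyde; 9 2-bromo-1-[2-methoxy-4-(methoxymethoxy)-3-(3-methylbut-2-en-1-yl)phenyl]ethan-1-one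
Product: 15 2-{2-[2-methoxy-4-(methoxymethoxy)-3-(3-methylbut-2-en-1-yl)phenyl]-2-oxoethoxy}-4,6-bis(methoxymethoxy)-3,5-bis(3-methylbut-2-en-1-yl)benzaldehyde
Conditions: K2CO3, DMF, 0 °C to rt, quenched at full conversion
Reagents that add atoms: none
Why: Williamson ether synthesis joins the only free phenol to a highly SN2-reactive α-bromoketone; carbonate at or below room temperature and a prompt quench keep the product from base-mediated aldol condensation to a 2-aroylbenzofuran (Rap–Stoermer reaction).

Step 10
Reactants: 15 2-{2-[2-methoxy-4-(methoxymethoxy)-3-(3-methylbut-2-en-1-yl)phenyl]-2-oxoethoxy}-4,6-bis(methoxymethoxy)-3,5-bis(3-methylbut-2-en-1-yl)benzaldehyde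
Product: 16 rac-3-hydroxy-3-[2-methoxy-4-(methoxymethoxy)-3-(3-methylbut-2-en-1-yl)phenyl]-5,7-bis(methoxymethoxy)-6,8-bis(3-methylbut-2-en-1-yl)chroman-4-one
Conditions: 2-(pentafluorophenyl)-6,7-dihydro-5H-pyrrolo[2,1-c][1,2,4]triazol-2-ium tetrafluoroborate (20 mol%), Et3N (20 mol%), degassed PhMe, 40 °C, Ar
Reagents that add atoms: none
Why: Triethylamine releases the triazolylidene, which adds to the formyl carbon of 15; proton transfer gives the Breslow enaminol, whose nucleophilic carbon (the future C4) attacks the tethered aroyl carbon (the future C3) before the carbene leaves the resulting alkoxide. This is the NHC-catalysed intramolecular crossed aldehyde–ketone benzoin reaction that converts 2-(2-oxoalkoxy)benzaldehydes into 3-hydroxychroman-4-ones. The pyranone ring closes in a 6-exo-trig mode. C3 is the only new stereocentre; the achiral catalyst gives it as a racemate on purpose, since step 11 removes it. The step needs the aldehyde as donor and the ketone as acceptor, which is secured because a ketone cannot form a Breslow intermediate and because the aldehyde, flanked by two alkoxy groups, cannot accept a second molecule of itself. Enolisation of the O–CH2–CO unit and aldol closure onto the formyl group to a 2-aroylbenzofuran is held back by using only a catalytic amount of a weak amine base in toluene.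

Step 11
Reactants: 16 rac-3-hydroxy-3-[2-methoxy-4-(methoxymethoxy)-3-(3-methylbut-2-en-1-yl)phenyl]-5,7-bis(methoxymethoxy)-6,8-bis(3-methylbut-2-en-1-yl)chroman-4-one
Product: 17 3-[2-methoxy-4-(methoxymethoxy)-3-(3-methylbut-2-en-1-yl)phenyl]-5,7-bis(methoxymethoxy)-6,8-bis(3-methylbut-2-en-1-yl)-4H-chromen-4-one
Conditions: Burgess reagent (2 equiv), THF, 60 °C
Reagents that add atoms: none
Why: Burgess dehydration (sulfamate formation at the tertiary carbinol, then syn-elimination) has only the C2 hydrogens as β-hydrogens, so it can give only the C2=C3 alkene of the 4-pyranone, under neutral conditions that leave MOM ethers and prenyl groups untouched; the transient C3 stereocentre disappears.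

Step 12
Reactants: 17 3-[2-methoxy-4-(methoxymethoxy)-3-(3-methylbut-2-en-1-yl)phenyl]-5,7-bis(methoxymethoxy)-6,8-bis(3-methylbut-2-en-1-yl)-4H-chromen-4-one
Product: 18 5,7-dihydroxy-3-[4-hydroxy-2-methoxy-3-(3-methylbut-2-en-1-yl)phenyl]-6,8-bis(3-methylbut-2-en-1-yl)-4H-chromen-4-one (target)
Conditions: 3 M aq. HCl, MeOH–THF, 45 °C, short contact time
Reagents that add atoms: none
Why: Acid-catalysed acetal cleavage (transacetalisation to methanol) removes the three aryl MOM ethers; mild acid and short contact are chosen so that the freed ortho-prenylphenols do not cyclise to chromans, and the aryl methyl ether is stable.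

**Compound list**

1 | 2',4'-dihydroxyacetophenone | CC(=O)c1ccc(O)cc1O | starting material
2 | 3-chloro-3-methylbut-1-yne | C#CC(C)(C)Cl | starting material
3 | 1-[2-hydroxy-4-(2-methylbut-3-yn-2-yloxy)phenyl]ethan-1-one | CC(=O)c1ccc(OC(C)(C)C#C)cc1O | intermediate
4 | 1-[2-hydroxy-4-(2-methylbut-3-en-2-yloxy)phenyl]ethan-1-one | CC(=O)c1ccc(OC(C)(C)C=C)cc1O | intermediate
5 | 1-[2,4-dihydroxy-3-(3-methylbut-2-en-1-yl)phenyl]ethan-1-one | CC(=O)c1ccc(O)c(CC=C(C)C)c1O | intermediate
6 | 1-[2-hydroxy-4-(methoxymethoxy)-3-(3-methylbut-2-en-1-yl)phenyl]ethan-1-one | CC(=O)c1ccc(OCOC)c(CC=C(C)C)c1O | intermediate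
7 | 1-[2-methoxy-4-(methoxymethoxy)-3-(3-methylbut-2-en-1-yl)phenyl]ethan-1-one | CC(=O)c1ccc(OCOC)c(CC=C(C)C)c1OC | intermediate
8 | {1-[2-methoxy-4-(methoxymethoxy)-3-(3-methylbut-2-en-1-yl)phenyl]ethenyloxy}trimethylsilane (not isolated) | C=C(O[Si](C)(C)C)c1ccc(OCOC)c(CC=C(C)C)c1OC | intermediate
9 | 2-bromo-1-[2-methoxy-4-(methoxymethoxy)-3-(3-methylbut-2-en-1-yl)phenyl]ethan-1-one | O=C(CBr)c1ccc(OCOC)c(CC=C(C)C)c1OC | intermediate
10 | 2,4,6-trihydroxybenzaldehyde | O=Cc1c(O)cc(O)cc1O | starting material
11 | prenyl bromide (1-bromo-3-methylbut-2-ene) | CC(C)=CCBr | starting material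
12 | 2,4,6-trihydroxy-3-(3-methylbut-2-en-1-yl)benzaldehyde (not isolated) | O=Cc1c(O)cc(O)c(CC=C(C)C)c1O | intermediate
13 | 2,4,6-trihydroxy-3,5-bis(3-methylbut-2-en-1-yl)benzaldehyde | O=Cc1c(O)c(CC=C(C)C)c(O)c(CC=C(C)C)c1O | intermediate
14 | 2-hydroxy-4,6-bis(methoxymethoxy)-3,5-bis(3-methylbut-2-en-1-yl)benzaldehyde | O=Cc1c(O)c(CC=C(C)C)c(OCOC)c(CC=C(C)C)c1OCOC | intermediate
15 | 2-{2-[2-methoxy-4-(methoxymethoxy)-3-(3-methylbut-2-en-1-yl)phenyl]-2-oxoethoxy}-4,6-bis(methoxymethoxy)-3,5-bis(3-methylbut-2-en-1-yl)benzaldehyde | O=Cc1c(OCOC)c(CC=C(C)C)c(OCOC)c(CC=C(C)C)c1OCC(=O)c1ccc(OCOC)c(CC=C(C)C)c1OC | intermediate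
16 | rac-3-hydroxy-3-[2-methoxy-4-(methoxymethoxy)-3-(3-methylbut-2-en-1-yl)phenyl]-5,7-bis(methoxymethoxy)-6,8-bis(3-methylbut-2-en-1-yl)chroman-4-one (racemic at C3) | COc1c(C2(O)COc3c(CC=C(C)C)c(OCOC)c(CC=C(C)C)c(OCOC)c3C2=O)ccc(OCOC)c1CC=C(C)C | intermediate
17 | 3-[2-methoxy-4-(methoxymethoxy)-3-(3-methylbut-2-en-1-yl)phenyl]-5,7-bis(methoxymethoxy)-6,8-bis(3-methylbut-2-en-1-yl)-4H-chromen-4-one | COc1c(-c2coc3c(CC=C(C)C)c(OCOC)c(CC=C(C)C)c(OCOC)c3c2=O)ccc(OCOC)c1CC=C(C)C | intermediate
18 | 5,7-dihydroxy-3-[4-hydroxy-2-methoxy-3-(3-methylbut-2-en-1-yl)phenyl]-6,8-bis(3-methylbut-2-en-1-yl)-4H-chromen-4-one (CNP0331360.0, achiral) | COc1c(-c2coc3c(CC=C(C)C)c(O)c(CC=C(C)C)c(O)c3c2=O)ccc(O)c1CC=C(C)C | target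

**Step count**

Total: 12 steps. Longest linear sequence: 10 steps (steps 1–6, then 9–12); steps 7–8 form the second branch.

**Steps most likely to fail**

Step 10. The carbene may add too slowly to a formyl group that stands between two alkoxy groups on an electron-rich ring, so that enolisation of the O–CH2–CO unit and aldol condensation onto the aldehyde consume the substrate instead. The fallback sets out from 15 and returns at 18; it reshapes the donor aldehyde and not only the catalyst. The MOM group ortho to the formyl group of 15 should be the most acid-labile of the three, because the neighbouring carbonyl assists its cleavage. It would be removed with dilute HCl in MeOH–THF at 0 °C to give 2-hydroxy-6-{2-[2-methoxy-4-(methoxymethoxy)-3-prenylphenyl]-2-oxoethoxy}-4-(methoxymethoxy)-3,5-diprenylbenzaldehyde F1. In F1 the small, hydrogen-bonded hydroxyl opens the approach to the formyl carbon and polarises it. The triazolylidene/Et3N benzoin cyclisation applied to F1 should give the racemic 3,5-dihydroxyisoflavanone F2. SOCl2–pyridine at 0 °C would dehydrate its tertiary carbinol to the 5-hydroxy-7,4'-bis-MOM isoflavone F3; the chelated 5-OH is the least reactive hydroxyl, and any aryl chlorosulfite formed there is hydrolysed on work-up. The conditions of step 12 then remove the two remaining MOM groups and give 18.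

Step 7. Nuclear alkylation may stop at the mono-prenyl stage or run on to geminal, dearomatising prenylation, and O-alkylation competes, so the wanted bis-C-prenyl compound may be a minor part of the mixture. The fallback sets out from prenyl bromide 11 and commercial phloroglucinol (Oc1cc(O)cc(O)c1) and returns at 14; it replaces phenoxide alkylation by directed ortho-metalation. Phloroglucinol with MOMCl/NaH in DMF gives 1,3,5-tris(methoxymethoxy)benzene F4. Lithiation between two MOM ethers (n-BuLi, THF, 0 °C) and alkylation with 11 (cat. CuBr·SMe2) gives the mono-prenyl arene F5. A second lithiation/prenylation gives the 2,4-diprenyl arene F6. A third lithiation at the last ring position and a DMF quench give 2,4,6-tris(methoxymethoxy)-3,5-diprenylbenzaldehyde F7. Carbonyl-assisted cleavage of one ortho MOM group (dilute HCl, MeOH–THF, 0 °C) then gives 14; the first hydroxyl freed ties up the formyl oxygen in a hydrogen bond, so the second ortho MOM group loses the same assistance.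

Step 11. Sulfamate formation at the hindered tertiary carbinol may be sluggish, or the sulfamate may ionise and suffer a 1,2-shift before elimination. The fallback sets out from 16 and returns at 18 with no new compound; it replaces the syn-elimination by an acid E1 process merged with the deprotection. Treating 16 with 3 M HCl in MeOH–THF at 50 °C should ionise the C3–OH to a tertiary cation that is stabilised by the 2'-methoxy and 4'-oxygen of ring B. Loss of a C2 proton gives the pyranone while the same acid removes the three MOM groups, with the reaction stopped early to spare the prenyl groups.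

**Further compounds**

F1 | step 10 | 2-hydroxy-6-{2-[2-methoxy-4-(methoxymethoxy)-3-(3-methylbut-2-en-1-yl)phenyl]-2-oxoethoxy}-4-(methoxymethoxy)-3,5-bis(3-methylbut-2-en-1-yl)benzaldehyde | O=Cc1c(O)c(CC=C(C)C)c(OCOC)c(CC=C(C)C)c1OCC(=O)c1ccc(OCOC)c(CC=C(C)C)c1OC
F2 | step 10 | rac-3,5-dihydroxy-3-[2-methoxy-4-(methoxymethoxy)-3-(3-methylbut-2-en-1-yl)phenyl]-7-(methoxymethoxy)-6,8-bis(3-methylbut-2-en-1-yl)chroman-4-one | COc1c(C2(O)COc3c(CC=C(C)C)c(OCOC)c(CC=C(C)C)c(O)c3C2=O)ccc(OCOC)c1CC=C(C)C
F3 | step 10 | 5-hydroxy-3-[2-methoxy-4-(methoxymethoxy)-3-(3-methylbut-2-en-1-yl)phenyl]-7-(methoxymethoxy)-6,8-bis(3-methylbut-2-en-1-yl)-4H-chromen-4-one | COc1c(-c2coc3c(CC=C(C)C)c(OCOC)c(CC=C(C)C)c(O)c3c2=O)ccc(OCOC)c1CC=C(C)C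
F4 | step 7 | 1,3,5-tris(methoxymethoxy)benzene | COCOc1cc(OCOC)cc(OCOC)c1
F5 | step 7 | 1,3,5-tris(methoxymethoxy)-2-(3-methylbut-2-en-1-yl)benzene | COCOc1cc(OCOC)c(CC=C(C)C)c(OCOC)c1
F6 | step 7 | 1,3,5-tris(methoxymethoxy)-2,4-bis(3-methylbut-2-en-1-yl)benzene | COCOc1cc(OCOC)c(CC=C(C)C)c(OCOC)c1CC=C(C)C
F7 | step 7 | 2,4,6-tris(methoxymethoxy)-3,5-bis(3-methylbut-2-en-1-yl)benzaldehyde | O=Cc1c(OCOC)c(CC=C(C)C)c(OCOC)c(CC=C(C)C)c1OCOC
F0 | step 11 | none | none
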